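**Plan**

1. Retrosynthetic cuts, in order: the (Z)-enoate C=C and the C19–O ester bond; the two methylene carbons of the diene (C16 and C15, both grown from a C14 aldehyde); the C8–O bond (back to an 8(17)-alkene); then C4–C5 and C9–C10 in one operation, which opens rings A and B to an open chain; last, C1–C2 and C11–C12 of that chain.
2. Enabling feature: C4 is quaternary, carries the oxygenated C19 and sits next to C3 in ring A. With C19 as an ester and a temporary ketone on C3, C4 becomes the central carbon of a 1,3-dicarbonyl that can be oxidised to an electrophilic radical. C5=C10 and C8=C9 are then the two E-trisubstituted alkenes of a head-to-tail isoprenoid chain that folds into the trans-decalin (rings A and B).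
3. Forward: geranyl bromide is extended at C11–C12 and at C1–C2. An oxidative radical cascade closes ring A (C4–C5), then ring B (C9–C10), and leaves the C8=C17 alkene. C3 is then deoxygenated, C8 hydrated, and the diene and the (Z)-feruloyl ester are built last.
4. Stereochemistry: C5, C9 and C10 come from the E alkenes through chair-like closures; C4 from the axial preference of the ester; the absolute configuration from a (−)-8-phenylmenthyl ester; C8 from α-face epoxidation and hydride opening at C17; the Z alkene from a Still–Gennari olefination.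
5. Helpers and their removal: the C3 ketone (Barton–McCombie), the auxiliary (LiAlH4, which also brings C19 to the alcohol level), and the dioxolane on C14 (acid).

Key step: step 6

Remark: labdane numbering is used for the bicyclic compounds (C19 is the axial β carbon on C4, C18 the equatorial α methyl; 5α-H, 9α-H and 10β-CH3 as in the labdane parent); the facial sense of (−)-8-phenylmenthol is assumed, by analogy with the known behaviour of 8-phenylmenthyl α-methyl β-keto esters in this cyclisation type, to lead to the 10β-methyl series, and [bis(2,2,2-trifluoroethoxy)phosphoryl]acetic acid is taken as a purchasable reagent.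

**Route**

Step 1
Reactants: 1 geranyl bromide; 2 2-(2-bromoethyl)-1,3-dioxolane
Product: 4 2-[(4E)-5,9-dimethyldeca-4,8-dien-1-yl]-1,3-dioxolane, via Grignard reagent 3 (not isolated)
Conditions: 2, Mg, THF, 25–30 °C; then 1, Li2CuCl4 (3 mol%), THF, −10 °C to rt
Reagents that add atoms: none
Why: Copper-catalysed cross-coupling of a primary allylic bromide with an alkyl Grignard reagent proceeds by direct α-substitution with retention of the E alkene, and the dioxolane Grignard reagent is stable below 30 °C.

Step 2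
Reactants: 4 2-[(4E)-5,9-dimethyldeca-4,8-dien-1-yl]-1,3-dioxolane
Product: 5 (2E,6E)-10-(1,3-dioxolan-2-yl)-2,6-dimethyldeca-2,6-dien-1-ol
Conditions: SeO2 (0.3 equiv), t-BuOOH (3 equiv), CH2Cl2, 0 °C to rt
Reagents that add atoms: selenium dioxide, O=[Se]=O (oxygen donor, re-formed by the hydroperoxide); tert-butyl hydroperoxide, CC(C)(C)OO
Why: Selenium dioxide allylic oxidation (ene reaction then [2,3]-sigmatropic shift) attacks the more accessible terminal trisubstituted alkene at its E methyl group, giving the (E)-allylic alcohol while the internal alkene and the dioxolane are left alone.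

Step 3
Reactants: 5 (2E,6E)-10-(1,3-dioxolan-2-yl)-2,6-dimethyldeca-2,6-dien-1-ol
Product: 6 2-[(4E,8E)-10-bromo-5,9-dimethyldeca-4,8-dien-1-yl]-1,3-dioxolane
Conditions: CBr4, PPh3, CH2Cl2, −20 to 0 °C
Reagents that add atoms: tetrabromomethane, BrC(Br)(Br)Br
Why: The Appel reaction converts the primary allylic alcohol into the bromide by SN2 displacement of the alkoxyphosphonium ion under near-neutral conditions that keep the dioxolane and both E alkenes.

Step 4
Reactants: 7 ethyl 2-methyl-3-oxobutanoate; 8 (−)-8-phenylmenthol [(1R,2S,5R)-5-methyl-2-(2-phenylpropan-2-yl)cyclohexan-1-ol]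
Product: 9 (1R,2S,5R)-5-methyl-2-(2-phenylpropan-2-yl)cyclohexyl 2-methyl-3-oxobutanoate (C2 epimers)
Conditions: DMAP (0.3 equiv), toluene, reflux, 4 Å molecular sieves (removal of EtOH)
Reagents that add atoms: none
Why: DMAP-catalysed transesterification of a β-keto ester runs through the acylketene, which is trapped even by the hindered secondary alcohol, and removal of ethanol drives it to completion; the C2 centre is erased in step 6.

Step 5
Reactants: 9 (1R,2S,5R)-5-methyl-2-(2-phenylpropan-2-yl)cyclohexyl 2-methyl-3-oxobutanoate; 6 2-[(4E,8E)-10-bromo-5,9-dimethyldeca-4,8-dien-1-yl]-1,3-dioxolane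
Product: 11 (1R,2S,5R)-5-methyl-2-(2-phenylpropan-2-yl)cyclohexyl (6E,10E)-14-(1,3-dioxolan-2-yl)-2,6,10-trimethyl-3-oxotetradeca-6,10-dienoate, via dianion 10 (not isolated)
Conditions: NaH, THF, 0 °C; n-BuLi, 0 °C; then 6, 0 °C; aq. NH4Cl
Reagents that add atoms: none
Why: γ-Alkylation of the β-keto ester dianion, whose terminal carbanion is the more reactive site, with the allylic bromide is an SN2 reaction that leaves the E alkenes and the dioxolane untouched.

Step 6
Reactants: 11 (1R,2S,5R)-5-methyl-2-(2-phenylpropan-2-yl)cyclohexyl (6E,10E)-14-(1,3-dioxolan-2-yl)-2,6,10-trimethyl-3-oxotetradeca-6,10-dienoate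
Product: 12 (−)-8-phenylmenthyl 14,14-(ethylenedioxy)-3-oxo-15,16-dinorlabd-8(17)-en-19-oate
Conditions: Mn(OAc)3·2H2O (2.2 equiv), Cu(OAc)2·H2O (1.0 equiv), degassed AcOH (0.05 M), rt
Reagents that add atoms: none
Why: Mn(OAc)3 converts the α-methyl β-keto ester into its manganese enolate and oxidises it to the electrophilic C4 radical, which adds 6-endo-trig to C5 of the (E)-C5=C10 alkene (C4–C5 bond, ring A); the tertiary C10 radical then adds 6-endo-trig to C9 of the (E)-C8=C9 alkene (C9–C10 bond, ring B), and the tertiary C8 radical is intercepted by Cu(OAc)2 and loses a hydrogen of the C17 methyl to give the exocyclic alkene. The closest known reaction type is the Mn(OAc)3/Cu(OAc)2 oxidative radical polycyclisation of polyenyl α-methyl β-keto esters, including its 8-phenylmenthyl ester variant. Both rings close through chair-like transition states, so the E geometry of the two alkenes should translate into the trans ring fusion (5α-H, 10β-CH3) and the equatorial 9β side chain. At C4 the ester, turned anti to the oxygen of the in-ring C3 ketone, takes the axial position on the forming chair, which puts C19 cis to the C10 methyl and leaves the C4 methyl equatorial. The absolute sense comes from the auxiliary, whose phenyl ring covers one face of the planar C4 radical so that the alkene approaches the open face. The step needs 6-endo over 5-exo closure, secured by the fully substituted proximal alkene carbons C10 and C8 and by the ring ketone, and oxidation of the C8 radical faster than hydrogen abstraction, secured by the stoichiometric Cu(OAc)2.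

Step 7
Reactants: 12 (−)-8-phenylmenthyl 14,14-(ethylenedioxy)-3-oxo-15,16-dinorlabd-8(17)-en-19-oate
Product: 13 (−)-8-phenylmenthyl 14,14-(ethylenedioxy)-3β-hydroxy-15,16-dinorlabd-8(17)-en-19-oate
Conditions: NaBH4, THF/MeOH, 0 °C
Reagents that add atoms: none
Why: NaBH4 reduces the ring ketone but not the hindered ester, hydride entering along the axial α trajectory away from the axial C19 ester to give mainly the equatorial 3β alcohol, a centre that is removed in step 9.

Step 8
Reactants: 13 (−)-8-phenylmenthyl 14,14-(ethylenedioxy)-3β-hydroxy-15,16-dinorlabd-8(17)-en-19-oate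
Product: 14 (−)-8-phenylmenthyl 14,14-(ethylenedioxy)-3β-[(imidazol-1-ylcarbonothioyl)oxy]-15,16-dinorlabd-8(17)-en-19-oate
Conditions: 1,1′-thiocarbonyldiimidazole, DMAP (cat.), toluene, 90 °C
Reagents that add atoms: 1,1′-thiocarbonyldiimidazole, S=C(n1ccnc1)n1ccnc1
Why: Thioacylation with 1,1′-thiocarbonyldiimidazole needs no strong base, so the β-hydroxy ester cannot undergo retro-aldol cleavage, and it gives the radical-labile thiocarbonyl derivative for the Barton–McCombie reaction.

Step 9
Reactants: 14 (−)-8-phenylmenthyl 14,14-(ethylenedioxy)-3β-[(imidazol-1-ylcarbonothioyl)oxy]-15,16-dinorlabd-8(17)-en-19-oate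
Product: 15 (−)-8-phenylmenthyl 14,14-(ethylenedioxy)-15,16-dinorlabd-8(17)-en-19-oate
Conditions: Bu3SnH, AIBN (cat.), toluene, reflux
Reagents that add atoms: none
Why: Barton–McCombie deoxygenation: the stannyl radical adds to C=S, the C3–O bond fragments, and the secondary C3 radical, which has no alkene within reach, takes hydrogen from Bu3SnH.

Step 10
Reactants: 15 (−)-8-phenylmenthyl 14,14-(ethylenedioxy)-15,16-dinorlabd-8(17)-en-19-oate
Product: 16 (−)-8-phenylmenthyl 8α,17-epoxy-14,14-(ethylenedioxy)-15,16-dinorlabdan-19-oate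
Conditions: mCPBA, NaHCO3, CH2Cl2, 0 °C
Reagents that add atoms: mCPBA (3-chloroperoxybenzoic acid), OOC(=O)c1cccc(Cl)c1
Why: Prilezhaev epoxidation of the 1,1-disubstituted 8(17)-alkene should occur from the α face, which is free of the axial C10 methyl group, and so sets C8 with oxygen α, while the hindered ester, the dioxolane and the phenyl ring do not react.

Step 11
Reactants: 16 (−)-8-phenylmenthyl 8α,17-epoxy-14,14-(ethylenedioxy)-15,16-dinorlabdan-19-oate
Product: 18 8α,19-dihydroxy-15,16-dinorlabdan-14-al, via diol acetal 17 (not isolated)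
Conditions: LiAlH4, THF, 0 °C to reflux; then 1 M HCl, THF/H2O, rt
Reagents that add atoms: water, O
Why: LiAlH4 opens the epoxide by hydride attack at the primary C17 (8α tertiary alcohol and β C17 methyl, configuration from step 10) and reduces the hindered C19 ester to the primary alcohol with release of the auxiliary, and the acidic work-up hydrolyses the dioxolane to the aldehyde.

Step 12
Reactants: 18 8α,19-dihydroxy-15,16-dinorlabdan-14-al
Product: 19 8α,19-dihydroxy-15-norlabd-13(16)-en-14-al
Conditions: 37% aq. HCHO, pyrrolidine (10 mol%), EtCO2H (10 mol%), i-PrOH, 45 °C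
Reagents that add atoms: formaldehyde, C=O
Why: Amine-catalysed α-methylenation (Mannich condensation with formaldehyde, then elimination of the amine) turns the aldehyde CH2 at C13 into the C13=C16 methylene under conditions that tolerate both free hydroxyl groups.

Step 13
Reactants: 19 8α,19-dihydroxy-15-norlabd-13(16)-en-14-al
Product: 20 labda-13(16),14-diene-8α,19-diol
Conditions: Ph3PCH3Br (4 equiv), KOt-Bu (3.8 equiv), THF, 0 °C to rt
Reagents that add atoms: methyltriphenylphosphonium bromide, C[P+](c1ccccc1)(c1ccccc1)c1ccccc1.[Br-]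
Why: Wittig methylenation of the enal carbonyl (1,2-addition of the non-stabilised ylide) gives the 2-substituted buta-1,3-diene, the extra ylide only deprotonating the two hydroxyl groups.

Step 14
Reactants: 20 labda-13(16),14-diene-8α,19-diol; 21 [bis(2,2,2-trifluoroethoxy)phosphoryl]acetic acid
Product: 22 8α-hydroxylabda-13(16),14-dien-19-yl [bis(2,2,2-trifluoroethoxy)phosphoryl]acetate
Conditions: DCC, DMAP (cat.), CH2Cl2, 0 °C to rt
Reagents that add atoms: none
Why: Steglich esterification acylates only the primary C19 hydroxyl, the tertiary 8α hydroxyl being inert to the activated acid.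

Step 15
Reactants: 23 vanillin (4-hydroxy-3-methoxybenzaldehyde)
Product: 24 4-[(tert-butyldimethylsilyl)oxy]-3-methoxybenzaldehyde
Conditions: TBSCl, imidazole, DMF, rt
Reagents that add atoms: tert-butyldimethylsilyl chloride (TBSCl), CC(C)(C)[Si](C)(C)Cl
Why: Imidazole-promoted silylation protects the phenol so that the aldehyde stays electrophilic and no phenoxide forms in step 16.

Step 16
Reactants: 22 8α-hydroxylabda-13(16),14-dien-19-yl [bis(2,2,2-trifluoroethoxy)phosphoryl]acetate; 24 4-[(tert-butyldimethylsilyl)oxy]-3-methoxybenzaldehyde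
Product: 26 8α-hydroxylabda-13(16),14-dien-19-yl (2Z)-3-[4-(tert-butyldimethylsilyloxy)-3-methoxyphenyl]prop-2-enoate, via potassium phosphonate carbanion 25 (not isolated)
Conditions: KN(SiMe3)2 (1.05 equiv), 18-crown-6, THF, −78 °C; then 24, −78 °C, dark
Reagents that add atoms: none
Why: In the Still–Gennari modification of the Horner–Wadsworth–Emmons reaction the electron-poor trifluoroethyl phosphonate and the dissociated potassium counter-ion make elimination from the kinetic adduct faster than its equilibration, so the (Z)-enoate should form, and one equivalent of base deprotonates only the phosphonoacetate and not the tertiary alcohol.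

Step 17
Reactants: 26 8α-hydroxylabda-13(16),14-dien-19-yl (2Z)-3-[4-(tert-butyldimethylsilyloxy)-3-methoxyphenyl]prop-2-enoate
Product: 27 8α-hydroxylabda-13(16),14-dien-19-yl (2Z)-3-(4-hydroxy-3-methoxyphenyl)prop-2-enoate
Conditions: TBAF, AcOH (1:1), THF, 0 °C, dark
Reagents that add atoms: none
Why: Fluoride cleaves the aryl silyl ether, and the acetic acid buffer keeps the phenol protonated so that the (Z)-enoate is not isomerised through its phenoxide and the ester, diene and tertiary alcohol are untouched.

**Compound list**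

1 | geranyl bromide [(2E)-1-bromo-3,7-dimethylocta-2,6-diene] | CC(C)=CCC/C(C)=C/CBr | starting material
2 | 2-(2-bromoethyl)-1,3-dioxolane | BrCCC1OCCO1 | starting material
3 | [2-(1,3-dioxolan-2-yl)ethyl]magnesium bromide | Br[Mg]CCC1OCCO1 | intermediate
4 | 2-[(4E)-5,9-dimethyldeca-4,8-dien-1-yl]-1,3-dioxolane | CC(C)=CCC/C(C)=C/CCCC1OCCO1 | intermediate
5 | (2E,6E)-10-(1,3-dioxolan-2-yl)-2,6-dimethyldeca-2,6-dien-1-ol | OC/C(C)=C/CC/C(C)=C/CCCC1OCCO1 | intermediate
6 | 2-[(4E,8E)-10-bromo-5,9-dimethyldeca-4,8-dien-1-yl]-1,3-dioxolane | BrC/C(C)=C/CC/C(C)=C/CCCC1OCCO1 | intermediate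
7 | ethyl 2-methyl-3-oxobutanoate | CCOC(=O)C(C)C(C)=O | starting material
8 | (−)-8-phenylmenthol [(1R,2S,5R)-5-methyl-2-(2-phenylpropan-2-yl)cyclohexan-1-ol] | O[C@@H]1C[C@H](C)CC[C@H]1C(C)(C)c1ccccc1 | starting material
9 | (1R,2S,5R)-5-methyl-2-(2-phenylpropan-2-yl)cyclohexyl 2-methyl-3-oxobutanoate (C2 epimers) | CC(=O)C(C)C(=O)O[C@@H]1C[C@H](C)CC[C@H]1C(C)(C)c1ccccc1 | intermediate
10 | sodium lithium dianion of 9 (α-carbon and terminal methyl deprotonated) | [Na+].[Li+].[CH2-]C(=O)[C-](C)C(=O)O[C@@H]1C[C@H](C)CC[C@H]1C(C)(C)c1ccccc1 | intermediate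
11 | (1R,2S,5R)-5-methyl-2-(2-phenylpropan-2-yl)cyclohexyl (6E,10E)-14-(1,3-dioxolan-2-yl)-2,6,10-trimethyl-3-oxotetradeca-6,10-dienoate (C2 epimers) | CC(C(=O)O[C@@H]1C[C@H](C)CC[C@H]1C(C)(C)c1ccccc1)C(=O)CC/C(C)=C/CC/C(C)=C/CCCC1OCCO1 | intermediate
12 | (−)-8-phenylmenthyl 14,14-(ethylenedioxy)-3-oxo-15,16-dinorlabd-8(17)-en-19-oate | O1CCOC1CCC[C@@H]1[C@@]2(C)CCC(=O)[C@](C)(C(=O)O[C@@H]3C[C@H](C)CC[C@H]3C(C)(C)c3ccccc3)[C@@H]2CCC1=C | intermediate
13 | (−)-8-phenylmenthyl 14,14-(ethylenedioxy)-3β-hydroxy-15,16-dinorlabd-8(17)-en-19-oate | O1CCOC1CCC[C@@H]1[C@@]2(C)CC[C@H](O)[C@](C)(C(=O)O[C@@H]3C[C@H](C)CC[C@H]3C(C)(C)c3ccccc3)[C@@H]2CCC1=C | intermediate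
14 | (−)-8-phenylmenthyl 14,14-(ethylenedioxy)-3β-[(imidazol-1-ylcarbonothioyl)oxy]-15,16-dinorlabd-8(17)-en-19-oate | O1CCOC1CCC[C@@H]1[C@@]2(C)CC[C@H](OC(=S)n3ccnc3)[C@](C)(C(=O)O[C@@H]3C[C@H](C)CC[C@H]3C(C)(C)c3ccccc3)[C@@H]2CCC1=C | intermediate
15 | (−)-8-phenylmenthyl 14,14-(ethylenedioxy)-15,16-dinorlabd-8(17)-en-19-oate | O1CCOC1CCC[C@@H]1[C@@]2(C)CCC[C@](C)(C(=O)O[C@@H]3C[C@H](C)CC[C@H]3C(C)(C)c3ccccc3)[C@@H]2CCC1=C | intermediate
16 | (−)-8-phenylmenthyl 8α,17-epoxy-14,14-(ethylenedioxy)-15,16-dinorlabdan-19-oate | O1CCOC1CCC[C@@H]1[C@@]2(C)CCC[C@](C)(C(=O)O[C@@H]3C[C@H](C)CC[C@H]3C(C)(C)c3ccccc3)[C@@H]2CC[C@]14CO4 | intermediate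
17 | 14,14-(ethylenedioxy)-15,16-dinorlabdane-8α,19-diol | O1CCOC1CCC[C@@H]1[C@@]2(C)CCC[C@](C)(CO)[C@@H]2CC[C@@]1(C)O | intermediate
18 | 8α,19-dihydroxy-15,16-dinorlabdan-14-al | O=CCCC[C@@H]1[C@@]2(C)CCC[C@](C)(CO)[C@@H]2CC[C@@]1(C)O | intermediate
19 | 8α,19-dihydroxy-15-norlabd-13(16)-en-14-al | C=C(C=O)CC[C@@H]1[C@@]2(C)CCC[C@](C)(CO)[C@@H]2CC[C@@]1(C)O | intermediate
20 | labda-13(16),14-diene-8α,19-diol | C=CC(=C)CC[C@@H]1[C@@]2(C)CCC[C@](C)(CO)[C@@H]2CC[C@@]1(C)O | intermediate
21 | [bis(2,2,2-trifluoroethoxy)phosphoryl]acetic acid | OC(=O)CP(=O)(OCC(F)(F)F)OCC(F)(F)F | starting material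
22 | 8α-hydroxylabda-13(16),14-dien-19-yl [bis(2,2,2-trifluoroethoxy)phosphoryl]acetate | C=CC(=C)CC[C@@H]1[C@@]2(C)CCC[C@](C)(COC(=O)CP(=O)(OCC(F)(F)F)OCC(F)(F)F)[C@@H]2CC[C@@]1(C)O | intermediate
23 | vanillin (4-hydroxy-3-methoxybenzaldehyde) | COc1cc(C=O)ccc1O | starting material
24 | 4-[(tert-butyldimethylsilyl)oxy]-3-methoxybenzaldehyde | COc1cc(C=O)ccc1O[Si](C)(C)C(C)(C)C | intermediate
25 | potassium salt of the phosphonate carbanion of 22 | [K+].C=CC(=C)CC[C@@H]1[C@@]2(C)CCC[C@](C)(COC(=O)[CH-]P(=O)(OCC(F)(F)F)OCC(F)(F)F)[C@@H]2CC[C@@]1(C)O | intermediate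
26 | 8α-hydroxylabda-13(16),14-dien-19-yl (2Z)-3-[4-(tert-butyldimethylsilyloxy)-3-methoxyphenyl]prop-2-enoate | C=CC(=C)CC[C@@H]1[C@@]2(C)CCC[C@](C)(COC(=O)/C=C\c3ccc(O[Si](C)(C)C(C)(C)C)c(OC)c3)[C@@H]2CC[C@@]1(C)O | intermediate
27 | 8α-hydroxylabda-13(16),14-dien-19-yl (2Z)-3-(4-hydroxy-3-methoxyphenyl)prop-2-enoate | C=CC(=C)CC[C@@H]1[C@@]2(C)CCC[C@](C)(COC(=O)/C=C\c3ccc(O)c(OC)c3)[C@@H]2CC[C@@]1(C)O | target

**Step count**

Total step count: 17. Longest linear sequence: 15 steps (steps 1–3, 5–14, 16 and 17, from geranyl bromide); steps 4 and 15 are single-step branches.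

**Steps most likely to fail**

Step 6. The cascade may be cut short by oxidation of the C10 radical before ring B closes, the C8 radical may lose hydrogen from C7 or C9 instead of C17, the acidic oxidising medium may open the dioxolane, or the auxiliary may discriminate the two faces of the C4 radical only weakly. The fallback sets out from 11 and comes back at 12, and it separates radical generation from termination. Compound 11 would be deprotonated (NaH, THF, 0 °C) and selenenylated with PhSeCl to the α-phenylselanyl β-keto ester F1. Irradiation (visible light, benzene, rt) would start a phenylselanyl group-transfer radical chain in which the same C4 radical closes rings A and B and the C8 radical takes the PhSe group from a further molecule of the precursor, giving the C8 selenide F2 under neutral conditions. Oxidation (H2O2, pyridine, CH2Cl2, 0 °C) and syn-elimination of the selenoxide toward the C17 methyl would then give 12.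

Step 10. Oxygen transfer to the 8(17)-alkene may show poor facial selectivity, which would carry the C8 epimer into the tertiary alcohol. The fallback sets out from 15 and comes back at 18, and it replaces epoxidation and hydride opening by a hydrogen-atom-transfer hydration. Mukaiyama hydration of 15 (Co(acac)2, PhSiH3, O2, THF, rt; then PPh3) would place hydrogen on C17 and let the planar C8 radical capture oxygen on the α face away from the C10 methyl, giving the tertiary alcohol (−)-8-phenylmenthyl 14,14-(ethylenedioxy)-8α-hydroxy-15,16-dinorlabdan-19-oate F3. Under the conditions of step 11 (LiAlH4, then 1 M HCl) F3 would give 18.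

Step 16. The Z selectivity may be eroded by reversible addition to the electron-rich aldehyde, and the (Z)-enoate may isomerise to E during work-up. The fallback sets out from 20 and comes back at 26, and it makes the alkene E first and then inverts it with light. Diol 20 would be esterified (DCC, DMAP, CH2Cl2) with (diethoxyphosphoryl)acetic acid to 8α-hydroxylabda-13(16),14-dien-19-yl (diethoxyphosphoryl)acetate F4. A Masamune–Roush Horner–Wadsworth–Emmons reaction with 24 (LiCl, DBU, MeCN, rt) would give the (E)-enoate F5. Triplet-sensitised E to Z photoisomerisation (tris(2-phenylpyridinato)iridium, blue LEDs, MeCN, rt) would then enrich the Z isomer, with residual E isomer separated by chromatography and recycled, to give 26.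

**Further compounds**

F1 | step 6 | (1R,2S,5R)-5-methyl-2-(2-phenylpropan-2-yl)cyclohexyl (6E,10E)-14-(1,3-dioxolan-2-yl)-2,6,10-trimethyl-3-oxo-2-(phenylselanyl)tetradeca-6,10-dienoate (C2 epimers) | CC([Se]c1ccccc1)(C(=O)O[C@@H]1C[C@H](C)CC[C@H]1C(C)(C)c1ccccc1)C(=O)CC/C(C)=C/CC/C(C)=C/CCCC1OCCO1
F2 | step 6 | (−)-8-phenylmenthyl 14,14-(ethylenedioxy)-3-oxo-8-(phenylselanyl)-15,16-dinorlabdan-19-oate (C8 epimers) | O1CCOC1CCC[C@@H]1[C@@]2(C)CCC(=O)[C@](C)(C(=O)O[C@@H]3C[C@H](C)CC[C@H]3C(C)(C)c3ccccc3)[C@@H]2CCC1(C)[Se]c1ccccc1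
F3 | step 10 | (−)-8-phenylmenthyl 14,14-(ethylenedioxy)-8α-hydroxy-15,16-dinorlabdan-19-oate | O1CCOC1CCC[C@@H]1[C@@]2(C)CCC[C@](C)(C(=O)O[C@@H]3C[C@H](C)CC[C@H]3C(C)(C)c3ccccc3)[C@@H]2CC[C@@]1(C)O
F4 | step 16 | 8α-hydroxylabda-13(16),14-dien-19-yl (diethoxyphosphoryl)acetate | C=CC(=C)CC[C@@H]1[C@@]2(C)CCC[C@](C)(COC(=O)CP(=O)(OCC)OCC)[C@@H]2CC[C@@]1(C)O
F5 | step 16 | 8α-hydroxylabda-13(16),14-dien-19-yl (2E)-3-[4-(tert-butyldimethylsilyloxy)-3-methoxyphenyl]prop-2-enoate | C=CC(=C)CC[C@@H]1[C@@]2(C)CCC[C@](C)(COC(=O)/C=C/c3ccc(O[Si](C)(C)C(C)(C)C)c(OC)c3)[C@@H]2CC[C@@]1(C)O
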